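**Retrosynthetic overview**
- Target 37 is cut at the C3 ester into trienoic acid 31 and a furan 27. The furan masks the (Z)-8-oxo-7(11)-en-12-ol unit and is released by singlet oxygen at the end. The furan comes from butenolide 25, made by intramolecular Horner–Wadsworth–Emmons closure onto the C7 ketone.
- The strategy rests on this feature: C5 is the quaternary carbon carrying C14 and is the β-carbon of a ring B C7 ketone, and C4 is joined to C10 through C1–C3. Cutting C4–C5 therefore leads back to a 3-methylcyclohexenone carrying a 2-iodoalkenyl tether (14), closed by a reductive Heck reaction.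
- 14 comes from enone 12 (conjugate methylation, dehydrogenation). 12 comes from aldehyde 9 and methyl vinyl ketone by amine-catalysed Michael addition and aldol condensation (sets C10). 9 comes from an ynone by asymmetric transfer hydrogenation (sets C3).
- Ring order: ring B (step 8), ring A (step 11), the lactone/furan ring (steps 20–21), which is opened again in step 25.

Key step: step 11

Remark: eremophilane numbering is used for the bicyclic compounds (ring A = C1–C5 and C10, ring B = C5–C10, C14 on C5, C15 on C4, C11–C13 on C7); β is the face carrying C14, α the other face; the target is taken as the open hydroxy enone drawn, with H-10, C15 and O9 β and O3 α.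

**Route**

Step 1
Reactants: 1 methyl 5-chloro-5-oxopentanoate; 2 bis(trimethylsilyl)acetylene
Product: 3 methyl 5-oxo-7-(trimethylsilyl)hept-6-ynoate
Conditions: AlCl3, CH2Cl2, 0 °C
Reagents that add atoms: none
Why: Friedel–Crafts-type acylation of the silylalkyne with ipso-replacement of one silyl group should give the ynone, the methyl ester being inert to AlCl3 at this temperature.

Step 2
Reactants: 3 methyl 5-oxo-7-(trimethylsilyl)hept-6-ynoate
Product: 4 methyl (5R)-5-hydroxy-7-(trimethylsilyl)hept-6-ynoate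
Conditions: RuCl[(R,R)-TsDPEN](p-cymene) (cat.), iPrOH, rt
Reagents that add atoms: none
Why: Noyori asymmetric transfer hydrogenation of an alkynyl ketone, in which the (R,R)-diamine complex distinguishes the alkynyl from the alkyl flank and should deliver the (R)-carbinol that becomes C3.

Step 3
Reactants: 4 methyl (5R)-5-hydroxy-7-(trimethylsilyl)hept-6-ynoate
Product: 5 methyl (5R)-5-[(tert-butyldimethylsilyl)oxy]-7-(trimethylsilyl)hept-6-ynoate
Conditions: TBSCl, imidazole, DMF, rt
Reagents that add atoms: tert-butyldimethylsilyl chloride, CC(C)(C)[Si](C)(C)Cl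
Why: Standard silylation of the secondary propargylic alcohol, done at once so that the δ-hydroxy ester cannot lactonise.

Step 4
Reactants: 5 methyl (5R)-5-[(tert-butyldimethylsilyl)oxy]-7-(trimethylsilyl)hept-6-ynoate
Product: 6 methyl (5R)-5-[(tert-butyldimethylsilyl)oxy]hept-6-ynoate
Conditions: K2CO3, MeOH, rt
Reagents that add atoms: none
Why: Methanolysis cleaves the C(sp)–Si bond selectively, while the TBS ether and the methyl ester (degenerate exchange in methanol) should remain.

Step 5
Reactants: 6 methyl (5R)-5-[(tert-butyldimethylsilyl)oxy]hept-6-ynoate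
Product: 8 methyl (5R)-5-[(tert-butyldimethylsilyl)oxy]-6-iodohept-6-enoate, via alkenylstannane 7 (not isolated)
Conditions: Mo(CO)3(CNtBu)3 (cat.), Bu3SnH, hydroquinone, THF, 55 °C; then I2, CH2Cl2, 0 °C
Reagents that add atoms: iodine (I2), II
Why: Molybdenum-catalysed hydrostannation of propargylic ethers places tin on the internal carbon next to the oxygenated centre, and iododestannylation then gives the 2-iodoalkene without touching C3.

Step 6
Reactants: 8 methyl (5R)-5-[(tert-butyldimethylsilyl)oxy]-6-iodohept-6-enoate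
Product: 9 (5R)-5-[(tert-butyldimethylsilyl)oxy]-6-iodohept-6-enal
Conditions: iBu2AlH, CH2Cl2, −78 °C
Reagents that add atoms: none
Why: Partial reduction of the methyl ester through the tetrahedral aluminate that is stable at −78 °C should stop at the aldehyde and leave the alkenyl iodide and silyl ether intact.

Step 7
Reactants: 9 (5R)-5-[(tert-butyldimethylsilyl)oxy]-6-iodohept-6-enal; 10 methyl vinyl ketone
Product: 11 (2R,5R)-5-[(tert-butyldimethylsilyl)oxy]-6-iodo-2-(3-oxobutyl)hept-6-enal
Conditions: (S)-α,α-diphenylprolinol trimethylsilyl ether (10 mol %), ethyl 3,4-dihydroxybenzoate (20 mol %), neat, 4 °C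
Reagents that add atoms: none
Why: Enamine-catalysed Michael addition in which the (E)-enamine of 9 is shielded on one face by the diphenyl(silyloxy)methyl group, so the enone should add on the open face and set C10 as (R) under catalyst control, independent of the remote C3 centre.

Step 8
Reactants: 11 (2R,5R)-5-[(tert-butyldimethylsilyl)oxy]-6-iodo-2-(3-oxobutyl)hept-6-enal
Product: 12 (4R)-4-[(3R)-3-[(tert-butyldimethylsilyl)oxy]-4-iodopent-4-en-1-yl]cyclohex-2-en-1-one
Conditions: LiOH, iPrOH, rt
Reagents that add atoms: none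
Why: Intramolecular aldol condensation of the methyl ketone onto the aldehyde closes ring B as the only possible six-membered enone, and the mild base should leave C10 unchanged.

Step 9
Reactants: 12 (4R)-4-[(3R)-3-[(tert-butyldimethylsilyl)oxy]-4-iodopent-4-en-1-yl]cyclohex-2-en-1-one
Product: 13 {[(3S,4R)-4-[(3R)-3-[(tert-butyldimethylsilyl)oxy]-4-iodopent-4-en-1-yl]-3-methylcyclohex-1-en-1-yl]oxy}trimethylsilane
Conditions: MeMgBr, CuBr·SMe2 (10 mol %), TMSCl, HMPA, THF, −78 °C
Reagents that add atoms: methylmagnesium bromide, C[Mg]Br; chlorotrimethylsilane, C[Si](C)(C)Cl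
Why: Copper-catalysed conjugate addition with in situ silyl trapping brings in C14 anti to the C10 side chain (a centre erased in the next step) and gives the regiodefined enol ether, while the alkenyl iodide does not react with the Grignard reagent at −78 °C.

Step 10
Reactants: 13 {[(3S,4R)-4-[(3R)-3-[(tert-butyldimethylsilyl)oxy]-4-iodopent-4-en-1-yl]-3-methylcyclohex-1-en-1-yl]oxy}trimethylsilane
Product: 14 (4R)-4-[(3R)-3-[(tert-butyldimethylsilyl)oxy]-4-iodopent-4-en-1-yl]-3-methylcyclohex-2-en-1-one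
Conditions: IBX·4-methoxypyridine N-oxide, DMSO, rt
Reagents that add atoms: none
Why: Hypervalent-iodine dehydrogenation of the silyl enol ether gives the β-methyl enone, and is chosen over a Saegusa–Ito oxidation because zerovalent palladium released there could insert into the alkenyl iodide too early.

Step 11
Reactants: 14 (4R)-4-[(3R)-3-[(tert-butyldimethylsilyl)oxy]-4-iodopent-4-en-1-yl]-3-methylcyclohex-2-en-1-one
Product: 15 (4aR,7R,8aS)-7-[(tert-butyldimethylsilyl)oxy]-8a-methyl-8-methylideneoctahydronaphthalen-2(1H)-one (cis-fused; C7 ketone, C4=C15 exocyclic, 3α-OTBS)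
Conditions: Pd(OAc)2 (10 mol %), PPh3 (20 mol %), HCO2Na, Et4NCl, DMF, 80 °C
Reagents that add atoms: none
Why: Zerovalent palladium, formed in situ from Pd(OAc)2 and PPh3, inserts into the C4–I bond, and the alkenylpalladium species adds syn across C5=C6 of the enone with C4 bonding to the β-carbon C5 and palladium to C6, which creates the C4–C5 bond and the quaternary centre. The palladium enolate has no β-hydrogen for syn-elimination (C5 is fully substituted, C7 is the carbonyl), so formate intercepts it, loses CO2 and delivers hydride, giving the saturated ketone and returning zerovalent palladium. This is an intramolecular reductive Heck reaction (conjugate alkenylation), the known reaction type for alkenyl halides tethered to β,β-disubstituted cyclohexenones. Ring A closes in the 6-exo-trig mode, preferred over 7-endo attack at C6 by ring size and by the polarity of the enone. The new stereocentre C5 is controlled by C10, because the three-carbon tether can reach C5 only on the face to which it is attached, so C14 should end cis to H-10 (cis-fused decalin), while C3 and C10 are untouched. The step needs insertion to outrun formate reduction of the alkenylpalladium iodide, which the six-membered transition state, the electron-poor alkene and the sparingly soluble formate salt should secure.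

Step 12
Reactants: 15 (4aR,7R,8aS)-7-[(tert-butyldimethylsilyl)oxy]-8a-methyl-8-methylideneoctahydronaphthalen-2(1H)-one
Product: 16 (4aR,7R,8aS)-7-hydroxy-8a-methyl-8-methylideneoctahydronaphthalen-2(1H)-one
Conditions: Bu4NF, THF, 0 °C to rt
Reagents that add atoms: none
Why: Fluoride cleavage of the silyl ether frees the allylic C3 hydroxyl needed as directing group, and no centre is α to the ketone.

Step 13
Reactants: 16 (4aR,7R,8aS)-7-hydroxy-8a-methyl-8-methylideneoctahydronaphthalen-2(1H)-one
Product: 17 (4aR,7R,8R,8aS)-7-hydroxy-8,8a-dimethyloctahydronaphthalen-2(1H)-one (3α-hydroxy-10βH-eremophilan-7-one)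
Conditions: [Ir(cod)(PCy3)(py)]PF6 (5 mol %), H2 (1 atm), CH2Cl2, rt
Reagents that add atoms: none
Why: Hydroxyl-directed hydrogenation, in which the cationic iridium centre bound to O3 delivers hydrogen to the C4=C15 face syn to the hydroxyl, so H-4 ends cis to O3 and C15 trans to O3 and cis to C14, setting C4.

Step 14
Reactants: 17 3α-hydroxy-10βH-eremophilan-7-one
Product: 18 3α-(pivaloyloxy)-10βH-eremophilan-7-one
Conditions: pivaloyl chloride, pyridine, DMAP, CH2Cl2, rt
Reagents that add atoms: pivaloyl chloride, CC(C)(C)C(Cl)=O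
Why: Acylation gives an ester without α-hydrogens that should survive amide base, OsO4 and NaH and that the lactone-reducing hydride of step 21 removes in the same operation.

Step 15
Reactants: 18 3α-(pivaloyloxy)-10βH-eremophilan-7-one
Product: 19 3α-(pivaloyloxy)-7-(trimethylsilyloxy)-10βH-eremophil-7-ene (C7=C8 silyl enol ether)
Conditions: LiN(iPr)2, TMSCl, THF, −78 °C
Reagents that add atoms: chlorotrimethylsilane, C[Si](C)(C)Cl
Why: Kinetic deprotonation should occur at C8 and not at the neopentylic C6 next to the quaternary C5, and any C6 regioisomer is harmless because it cannot be dehydrogenated (C5 carries no hydrogen).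

Step 16
Reactants: 19 3α-(pivaloyloxy)-7-(trimethylsilyloxy)-10βH-eremophil-7-ene
Product: 20 3α-(pivaloyloxy)-10βH-eremophil-8-en-7-one
Conditions: Pd(OAc)2, MeCN, rt
Reagents that add atoms: none
Why: Saegusa–Ito oxidation, in which divalent palladium forms the oxa-π-allyl species from the enol ether and β-hydride elimination from C9 gives the C8=C9 enone under neutral conditions that leave C10 alone.

Step 17
Reactants: 20 3α-(pivaloyloxy)-10βH-eremophil-8-en-7-one
Product: 21 8β,9β-dihydroxy-3α-(pivaloyloxy)-10βH-eremophilan-7-one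
Conditions: OsO4 (5 mol %), N-methylmorpholine N-oxide, citric acid, tBuOH–H2O, rt
Reagents that add atoms: osmium tetroxide, O=[Os](=O)(=O)=O; N-methylmorpholine N-oxide, C[N+]1([O-])CCOCC1; water, O
Why: Catalytic syn-dihydroxylation should occur on the convex β-face, anti to C1 on the allylic carbon C10 (ring A covers the α-face), which sets C9 with its hydroxyl cis to H-10 and places O8 for the lactone.

Step 18
Reactants: 21 8β,9β-dihydroxy-3α-(pivaloyloxy)-10βH-eremophilan-7-one
Product: 22 8β-hydroxy-3α-(pivaloyloxy)-9β-(triethylsilyloxy)-10βH-eremophilan-7-one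
Conditions: TESCl (1.05 equiv), imidazole, DMF, −20 °C
Reagents that add atoms: chlorotriethylsilane, CC[Si](Cl)(CC)CC
Why: Regioselective silylation, because in the favoured two-chair conformer (C14 equatorial on ring B, which avoids a C14/O9 syn-diaxial contact) the C9 hydroxyl is equatorial while the C8 hydroxyl is axial and inductively deactivated by the adjacent ketone.

Step 19
Reactants: 22 8β-hydroxy-3α-(pivaloyloxy)-9β-(triethylsilyloxy)-10βH-eremophilan-7-one; 23 2-(diethoxyphosphoryl)propanoic acid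
Product: 24 8β-[2-(diethoxyphosphoryl)propanoyloxy]-3α-(pivaloyloxy)-9β-(triethylsilyloxy)-10βH-eremophilan-7-one
Conditions: DCC, DMAP, CH2Cl2, 0 °C to rt
Reagents that add atoms: none
Why: Steglich esterification of the only free hydroxyl puts the phosphonate on O8, next to the C7 ketone it is to attack.

Step 20
Reactants: 24 8β-[2-(diethoxyphosphoryl)propanoyloxy]-3α-(pivaloyloxy)-9β-(triethylsilyloxy)-10βH-eremophilan-7-one
Product: 25 3α-(pivaloyloxy)-9β-(triethylsilyloxy)-8αH,10βH-eremophil-7(11)-en-12,8-olide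
Conditions: NaH, THF, 0 °C to rt
Reagents that add atoms: none
Why: Intramolecular Horner–Wadsworth–Emmons reaction, in which the phosphonate carbon (the most acidic site, so deprotonation there should outrun enolisation at C8 that could expel the C9 silyloxy group) adds to the C7 ketone and the five-membered ring fixes the C7=C11 geometry.

Step 21
Reactants: 25 3α-(pivaloyloxy)-9β-(triethylsilyloxy)-8αH,10βH-eremophil-7(11)-en-12,8-olide
Product: 27 9β-(triethylsilyloxy)-10βH-furanoeremophilan-3α-ol, via lactol 26 (not isolated)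
Conditions: iBu2AlH (excess), CH2Cl2, −78 °C; then aq. citric acid, rt
Reagents that add atoms: none
Why: Hydride reduction of the butenolide stops at the lactol, which loses water on mild acid work-up to aromatise to the furan, while the same reagent cleaves the pivalate and the silyl ether should survive.

Step 22
Reactants: 28 (E)-non-3-en-2-one; 29 triethyl 4-phosphonocrotonate
Product: 30 ethyl (2E,4E,6E)-5-methyldodeca-2,4,6-trienoate
Conditions: LiN(SiMe3)2, THF, −78 to 0 °C
Reagents that add atoms: none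
Why: Vinylogous Horner–Wadsworth–Emmons olefination of the methyl ketone should favour the 4E isomer with the larger heptenyl group trans to the ester chain, the minor 4Z isomer being removed by chromatography.

Step 23
Reactants: 30 ethyl (2E,4E,6E)-5-methyldodeca-2,4,6-trienoate
Product: 31 (2E,4E,6E)-5-methyldodeca-2,4,6-trienoic acid
Conditions: LiOH, THF–MeOH–H2O, rt; then dil. HCl to pH 3
Reagents that add atoms: lithium hydroxide, [Li+].[OH-]
Why: Saponification of an ethyl ester that has no base-sensitive centre.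

Step 24
Reactants: 27 9β-(triethylsilyloxy)-10βH-furanoeremophilan-3α-ol; 31 (2E,4E,6E)-5-methyldodeca-2,4,6-trienoic acid
Product: 33 9β-(triethylsilyloxy)-10βH-furanoeremophilan-3α-yl (2E,4E,6E)-5-methyldodeca-2,4,6-trienoate, via mixed anhydride 32 (not isolated)
Conditions: 2,4,6-trichlorobenzoyl chloride, Et3N, THF, rt; then 27, DMAP, toluene, rt
Reagents that add atoms: none
Why: Yamaguchi esterification acylates the hindered secondary C3 hydroxyl, the only free hydroxyl, under conditions that furans and silyl ethers tolerate.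

Step 25
Reactants: 33 9β-(triethylsilyloxy)-10βH-furanoeremophilan-3α-yl (2E,4E,6E)-5-methyldodeca-2,4,6-trienoate
Product: 35 (7(11)Z)-8,12-dioxo-9β-(triethylsilyloxy)-10βH-eremophil-7(11)-en-3α-yl (2E,4E,6E)-5-methyldodeca-2,4,6-trienoate, via furan endoperoxide 34 (not isolated)
Conditions: O2, visible light, tetraphenylporphyrin, CH2Cl2, −78 °C; then Me2S, −78 °C to rt
Reagents that add atoms: oxygen, O=O
Why: Singlet oxygen adds [4+2] to the electron-rich furan far faster than to the ester-conjugated triene, and reduction of the endoperoxide with Me2S opens it to the cis-enedicarbonyl, so the ring origin of C8 and C12 fixes the Z geometry.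

Step 26
Reactants: 35 (7(11)Z)-8,12-dioxo-9β-(triethylsilyloxy)-10βH-eremophil-7(11)-en-3α-yl (2E,4E,6E)-5-methyldodeca-2,4,6-trienoate
Product: 36 (7(11)Z)-12-hydroxy-8-oxo-9β-(triethylsilyloxy)-10βH-eremophil-7(11)-en-3α-yl (2E,4E,6E)-5-methyldodeca-2,4,6-trienoate
Conditions: NaBH4, CeCl3·7H2O, MeOH–CH2Cl2, −78 °C
Reagents that add atoms: none
Why: Luche 1,2-reduction should take the aldehyde, which is more electrophilic and far less hindered than the C8 ketone flanked by the tetrasubstituted alkene and the silyloxy carbon, and leaves the trienoate alone.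

Step 27
Reactants: 36 (7(11)Z)-12-hydroxy-8-oxo-9β-(triethylsilyloxy)-10βH-eremophil-7(11)-en-3α-yl (2E,4E,6E)-5-methyldodeca-2,4,6-trienoate
Product: 37 (3R,4R,5R,9R,10S,7(11)Z)-9,12-dihydroxy-8-oxoeremophil-7(11)-en-3-yl (2E,4E,6E)-5-methyldodeca-2,4,6-trienoate (target)
Conditions: HF·pyridine, pyridine, THF, 0 °C
Reagents that add atoms: none
Why: Buffered fluoride removes the triethylsilyl ether under near-neutral conditions meant to spare the ester, the α-ketol centre C9 and the (Z)-γ-hydroxy enone, which stronger acid could cyclise and dehydrate back to a furan.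

**Compound list**

1 | methyl 5-chloro-5-oxopentanoate | COC(=O)CCCC(Cl)=O | starting material
2 | bis(trimethylsilyl)acetylene | C[Si](C)(C)C#C[Si](C)(C)C | starting material
3 | methyl 5-oxo-7-(trimethylsilyl)hept-6-ynoate | COC(=O)CCCC(=O)C#C[Si](C)(C)C | intermediate
4 | methyl (5R)-5-hydroxy-7-(trimethylsilyl)hept-6-ynoate | COC(=O)CCC[C@@H](O)C#C[Si](C)(C)C | intermediate
5 | methyl (5R)-5-[(tert-butyldimethylsilyl)oxy]-7-(trimethylsilyl)hept-6-ynoate | COC(=O)CCC[C@@H](O[Si](C)(C)C(C)(C)C)C#C[Si](C)(C)C | intermediate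
6 | methyl (5R)-5-[(tert-butyldimethylsilyl)oxy]hept-6-ynoate | COC(=O)CCC[C@@H](O[Si](C)(C)C(C)(C)C)C#C | intermediate
7 | methyl (5R)-5-[(tert-butyldimethylsilyl)oxy]-6-(tributylstannyl)hept-6-enoate (not isolated) | COC(=O)CCC[C@@H](O[Si](C)(C)C(C)(C)C)C(=C)[Sn](CCCC)(CCCC)CCCC | intermediate
8 | methyl (5R)-5-[(tert-butyldimethylsilyl)oxy]-6-iodohept-6-enoate | COC(=O)CCC[C@@H](O[Si](C)(C)C(C)(C)C)C(I)=C | intermediate
9 | (5R)-5-[(tert-butyldimethylsilyl)oxy]-6-iodohept-6-enal | O=CCCC[C@@H](O[Si](C)(C)C(C)(C)C)C(I)=C | intermediate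
10 | methyl vinyl ketone | CC(=O)C=C | starting material
11 | (2R,5R)-5-[(tert-butyldimethylsilyl)oxy]-6-iodo-2-(3-oxobutyl)hept-6-enal | CC(=O)CC[C@H](C=O)CC[C@@H](O[Si](C)(C)C(C)(C)C)C(I)=C | intermediate
12 | (4R)-4-[(3R)-3-[(tert-butyldimethylsilyl)oxy]-4-iodopent-4-en-1-yl]cyclohex-2-en-1-one | O=C1CC[C@H](C=C1)CC[C@@H](O[Si](C)(C)C(C)(C)C)C(I)=C | intermediate
13 | {[(3S,4R)-4-[(3R)-3-[(tert-butyldimethylsilyl)oxy]-4-iodopent-4-en-1-yl]-3-methylcyclohex-1-en-1-yl]oxy}trimethylsilane (methyl trans to side chain) | C[Si](C)(C)OC1=C[C@@H](C)[C@@H](CC1)CC[C@@H](O[Si](C)(C)C(C)(C)C)C(I)=C | intermediate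
14 | (4R)-4-[(3R)-3-[(tert-butyldimethylsilyl)oxy]-4-iodopent-4-en-1-yl]-3-methylcyclohex-2-en-1-one | CC(C)(C)[Si](C)(C)O[C@H](CC[C@@H]1CCC(=O)C=C1C)C(I)=C | intermediate
15 | (4aR,7R,8aS)-7-[(tert-butyldimethylsilyl)oxy]-8a-methyl-8-methylideneoctahydronaphthalen-2(1H)-one | CC(C)(C)[Si](C)(C)O[C@@H]1CC[C@@H]2CCC(=O)C[C@]2(C)C1=C | intermediate
16 | (4aR,7R,8aS)-7-hydroxy-8a-methyl-8-methylideneoctahydronaphthalen-2(1H)-one | O[C@@H]1CC[C@@H]2CCC(=O)C[C@]2(C)C1=C | intermediate
17 | (4aR,7R,8R,8aS)-7-hydroxy-8,8a-dimethyloctahydronaphthalen-2(1H)-one (3α-hydroxy-10βH-eremophilan-7-one) | O[C@@H]1CC[C@@H]2CCC(=O)C[C@]2(C)[C@H]1C | intermediate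
18 | 3α-(pivaloyloxy)-10βH-eremophilan-7-one | CC(C)(C)C(=O)O[C@@H]1CC[C@@H]2CCC(=O)C[C@]2(C)[C@H]1C | intermediate
19 | 3α-(pivaloyloxy)-7-(trimethylsilyloxy)-10βH-eremophil-7-ene | CC(C)(C)C(=O)O[C@@H]1CC[C@@H]2CC=C(O[Si](C)(C)C)C[C@]2(C)[C@H]1C | intermediate
20 | 3α-(pivaloyloxy)-10βH-eremophil-8-en-7-one | CC(C)(C)C(=O)O[C@@H]1CC[C@@H]2C=CC(=O)C[C@]2(C)[C@H]1C | intermediate
21 | 8β,9β-dihydroxy-3α-(pivaloyloxy)-10βH-eremophilan-7-one | CC(C)(C)C(=O)O[C@@H]1CC[C@@H]2[C@@H](O)[C@@H](O)C(=O)C[C@]2(C)[C@H]1C | intermediate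
22 | 8β-hydroxy-3α-(pivaloyloxy)-9β-(triethylsilyloxy)-10βH-eremophilan-7-one | CC(C)(C)C(=O)O[C@@H]1CC[C@@H]2[C@@H](O[Si](CC)(CC)CC)[C@@H](O)C(=O)C[C@]2(C)[C@H]1C | intermediate
23 | 2-(diethoxyphosphoryl)propanoic acid (racemic) | CCOP(=O)(OCC)C(C)C(=O)O | starting material
24 | 8β-[2-(diethoxyphosphoryl)propanoyloxy]-3α-(pivaloyloxy)-9β-(triethylsilyloxy)-10βH-eremophilan-7-one (epimers at the phosphonate carbon) | CC(C)(C)C(=O)O[C@@H]1CC[C@@H]2[C@@H](O[Si](CC)(CC)CC)[C@@H](OC(=O)C(C)P(=O)(OCC)OCC)C(=O)C[C@]2(C)[C@H]1C | intermediate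
25 | 3α-(pivaloyloxy)-9β-(triethylsilyloxy)-8αH,10βH-eremophil-7(11)-en-12,8-olide | CC(C)(C)C(=O)O[C@@H]1CC[C@@H]2[C@@H](O[Si](CC)(CC)CC)[C@H]3OC(=O)C(C)=C3C[C@]2(C)[C@H]1C | intermediate
26 | 8,12-epoxy-9β-(triethylsilyloxy)-8αH,10βH-eremophil-7(11)-ene-3α,12-diol (lactol, not isolated) | O[C@@H]1CC[C@@H]2[C@@H](O[Si](CC)(CC)CC)[C@H]3OC(O)C(C)=C3C[C@]2(C)[C@H]1C | intermediate
27 | 9β-(triethylsilyloxy)-10βH-furanoeremophilan-3α-ol | O[C@@H]1CC[C@@H]2[C@@H](O[Si](CC)(CC)CC)c3occ(C)c3C[C@]2(C)[C@H]1C | intermediate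
28 | (E)-non-3-en-2-one | CCCCC/C=C/C(C)=O | starting material
29 | triethyl 4-phosphonocrotonate | CCOC(=O)/C=C/CP(=O)(OCC)OCC | starting material
30 | ethyl (2E,4E,6E)-5-methyldodeca-2,4,6-trienoate | CCCCC/C=C/C(C)=C/C=C/C(=O)OCC | intermediate
31 | (2E,4E,6E)-5-methyldodeca-2,4,6-trienoic acid | CCCCC/C=C/C(C)=C/C=C/C(=O)O | intermediate
32 | (2E,4E,6E)-5-methyldodeca-2,4,6-trienoic 2,4,6-trichlorobenzoic anhydride (not isolated) | CCCCC/C=C/C(C)=C/C=C/C(=O)OC(=O)c1c(Cl)cc(Cl)cc1Cl | intermediate
33 | 9β-(triethylsilyloxy)-10βH-furanoeremophilan-3α-yl (2E,4E,6E)-5-methyldodeca-2,4,6-trienoate | CCCCC/C=C/C(C)=C/C=C/C(=O)O[C@@H]1CC[C@@H]2[C@@H](O[Si](CC)(CC)CC)c3occ(C)c3C[C@]2(C)[C@H]1C | intermediate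
34 | 8,12-endoperoxide of furan 33 (not isolated) | CCCCC/C=C/C(C)=C/C=C/C(=O)O[C@@H]1CC[C@@H]2[C@@H](O[Si](CC)(CC)CC)C34OOC(O3)C(C)=C4C[C@]2(C)[C@H]1C | intermediate
35 | (7(11)Z)-8,12-dioxo-9β-(triethylsilyloxy)-10βH-eremophil-7(11)-en-3α-yl (2E,4E,6E)-5-methyldodeca-2,4,6-trienoate | CCCCC/C=C/C(C)=C/C=C/C(=O)O[C@@H]1CC[C@@H]2[C@@H](O[Si](CC)(CC)CC)C(=O)/C(=C(/C)C=O)C[C@]2(C)[C@H]1C | intermediate
36 | (7(11)Z)-12-hydroxy-8-oxo-9β-(triethylsilyloxy)-10βH-eremophil-7(11)-en-3α-yl (2E,4E,6E)-5-methyldodeca-2,4,6-trienoate | CCCCC/C=C/C(C)=C/C=C/C(=O)O[C@@H]1CC[C@@H]2[C@@H](O[Si](CC)(CC)CC)C(=O)/C(=C(/C)CO)C[C@]2(C)[C@H]1C | intermediate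
37 | (3R,4R,5R,9R,10S,7(11)Z)-9,12-dihydroxy-8-oxoeremophil-7(11)-en-3-yl (2E,4E,6E)-5-methyldodeca-2,4,6-trienoate | CCCCC/C=C/C(C)=C/C=C/C(=O)O[C@@H]1CC[C@@H]2[C@@H](O)C(=O)/C(=C(/C)CO)C[C@]2(C)[C@H]1C | target

**Step count**
- Total: 27 steps.
- Longest linear sequence: 25 steps (steps 1–21 and 24–27); the side-chain acid takes 2 steps (22–23).

**Steps most likely to fail**

1. Step 11 (key step). Formate may reduce the alkenylpalladium iodide before it inserts, or insertion at the fully substituted β-carbon may stall, so iodine would be lost without ring closure. Fallback: the C4–C5 bond would be made by a radical. Starting from 14, Bu3SnH and azobisisobutyronitrile in benzene at 80 °C (slow addition) generate the C4 alkenyl radical, which should add 6-exo to the enone β-carbon C5 on the tether face. Hydrogen transfer to the α-keto radical then gives 15, where the route is rejoined. This fallback makes no compound outside the list (F0).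

2. Step 18. The silyl chloride may not discriminate between the C9 and C8 hydroxyls, or the silyl group may migrate, which would later put the phosphonate ester on the wrong oxygen. Fallback: ring size, not hydroxyl reactivity, would decide which oxygen is acylated.
   - Starting from 21, 2,2-dimethoxypropane and pyridinium p-toluenesulfonate give 8β,9β-(isopropylidenedioxy)-3α-(pivaloyloxy)-10βH-eremophilan-7-one F1.
   - The lithium enolate of ethyl propanoate (LiN(iPr)2, THF, −78 °C) adds to the C7 ketone to give ethyl 2-[7-hydroxy-8β,9β-(isopropylidenedioxy)-3α-(pivaloyloxy)-10βH-eremophilan-7-yl]propanoate F2.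
   - Aqueous trifluoroacetic acid removes the acetonide, and the ester should close onto O8 as the five-membered lactone in preference to the six-membered lactone onto O9, giving 7,9β-dihydroxy-3α-(pivaloyloxy)-10βH-eremophilan-12,8-olide F3.
   - TESCl and imidazole silylate the secondary C9 hydroxyl but not the tertiary C7 hydroxyl, giving 7-hydroxy-3α-(pivaloyloxy)-9β-(triethylsilyloxy)-10βH-eremophilan-12,8-olide F4.
   - SOCl2 in pyridine dehydrates the tertiary alcohol into conjugation to give 25, where the route is rejoined.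

3. Step 25. The trienoate may compete for singlet oxygen or isomerise under irradiation while the furan is oxidised. Fallback: the furan would be opened before the side chain is attached.
   - Starting from 27, photooxygenation and Me2S as in step 25 give, through the 8,12-endoperoxide of furan 27 F5, (7(11)Z)-3α-hydroxy-8-oxo-9β-(triethylsilyloxy)-10βH-eremophil-7(11)-en-12-al F6.
   - Luche reduction gives (7(11)Z)-3α,12-dihydroxy-9β-(triethylsilyloxy)-10βH-eremophil-7(11)-en-8-one F7.
   - TESCl and imidazole at low temperature silylate the primary allylic hydroxyl in preference to the hindered secondary one, giving (7(11)Z)-3α-hydroxy-9β,12-bis(triethylsilyloxy)-10βH-eremophil-7(11)-en-8-one F8.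
   - Yamaguchi esterification with 31 (through 32) gives (7(11)Z)-8-oxo-9β,12-bis(triethylsilyloxy)-10βH-eremophil-7(11)-en-3α-yl (2E,4E,6E)-5-methyldodeca-2,4,6-trienoate F9.
   - HF·pyridine buffered with pyridine removes both silyl groups to give 37, where the route is rejoined.

Further compounds
F0 | step 11 | none | none
F1 | step 18 | 8β,9β-(isopropylidenedioxy)-3α-(pivaloyloxy)-10βH-eremophilan-7-one | CC(C)(C)C(=O)O[C@@H]1CC[C@@H]2[C@H]3OC(C)(C)O[C@H]3C(=O)C[C@]2(C)[C@H]1C
F2 | step 18 | ethyl 2-[7-hydroxy-8β,9β-(isopropylidenedioxy)-3α-(pivaloyloxy)-10βH-eremophilan-7-yl]propanoate | CC(C)(C)C(=O)O[C@@H]1CC[C@@H]2[C@H]3OC(C)(C)O[C@H]3C(O)(C(C)C(=O)OCC)C[C@]2(C)[C@H]1C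
F3 | step 18 | 7,9β-dihydroxy-3α-(pivaloyloxy)-10βH-eremophilan-12,8-olide | CC(C)(C)C(=O)O[C@@H]1CC[C@@H]2[C@@H](O)[C@H]3OC(=O)C(C)C3(O)C[C@]2(C)[C@H]1C
F4 | step 18 | 7-hydroxy-3α-(pivaloyloxy)-9β-(triethylsilyloxy)-10βH-eremophilan-12,8-olide | CC(C)(C)C(=O)O[C@@H]1CC[C@@H]2[C@@H](O[Si](CC)(CC)CC)[C@H]3OC(=O)C(C)C3(O)C[C@]2(C)[C@H]1C
F5 | step 25 | 8,12-endoperoxide of furan 27 | O[C@@H]1CC[C@@H]2[C@@H](O[Si](CC)(CC)CC)C34OOC(O3)C(C)=C4C[C@]2(C)[C@H]1C
F6 | step 25 | (7(11)Z)-3α-hydroxy-8-oxo-9β-(triethylsilyloxy)-10βH-eremophil-7(11)-en-12-al | O[C@@H]1CC[C@@H]2[C@@H](O[Si](CC)(CC)CC)C(=O)/C(=C(/C)C=O)C[C@]2(C)[C@H]1C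
F7 | step 25 | (7(11)Z)-3α,12-dihydroxy-9β-(triethylsilyloxy)-10βH-eremophil-7(11)-en-8-one | O[C@@H]1CC[C@@H]2[C@@H](O[Si](CC)(CC)CC)C(=O)/C(=C(/C)CO)C[C@]2(C)[C@H]1C
F8 | step 25 | (7(11)Z)-3α-hydroxy-9β,12-bis(triethylsilyloxy)-10βH-eremophil-7(11)-en-8-one | O[C@@H]1CC[C@@H]2[C@@H](O[Si](CC)(CC)CC)C(=O)/C(=C(/C)CO[Si](CC)(CC)CC)C[C@]2(C)[C@H]1C
F9 | step 25 | (7(11)Z)-8-oxo-9β,12-bis(triethylsilyloxy)-10βH-eremophil-7(11)-en-3α-yl (2E,4E,6E)-5-methyldodeca-2,4,6-trienoate | CCCCC/C=C/C(C)=C/C=C/C(=O)O[C@@H]1CC[C@@H]2[C@@H](O[Si](CC)(CC)CC)C(=O)/C(=C(/C)CO[Si](CC)(CC)CC)C[C@]2(C)[C@H]1C
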